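**Strategy**

The plan closes the pyran ring F of the lower (catechin) unit last, by forming its C4–C4a bond. An (S)-1-arylpropargyl ether on the C8a oxygen of ring D is cyclised by gold catalysis (6-endo-dig hydroarylation): the C4a–H of ring D, flanked by O1 and the C5 oxygen and para to the C7 oxygen, attacks the terminal alkyne carbon. Since C8 already carries the benzyl-protected upper (mesquitol) unit, C4a is the only free ortho position, so the 4→8 linkage is fixed by construction. Hydroboration of the resulting flav-3-ene then sets C3 trans to C2. The same propargyl acetate and the same cyclisation also build the upper unit.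

Key step: step 9

Remark (ring letters and target): the target is read as mesquitol-(4α→8)-catechin, upper unit 2R,3S,4S (2,3-trans-3,4-trans), lower unit 2R,3S; rings A/C/B belong to the upper unit and D/F/E to the lower unit.
Remark (assumptions): compounds 1, 4 and 10 are taken as commercial; the copper/(R,R)-Ph-pybox catalyst [2,6-bis((4R)-4-phenyl-4,5-dihydrooxazol-2-yl)pyridine] is assumed to give the (S)-propargyl ether, and the (S,S)-ligand is used if the opposite sense is found.

**Route**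

Step 1
Reactants: 1 3,4-bis(benzyloxy)benzaldehyde
Product: 2 rac-1-[3,4-bis(benzyloxy)phenyl]prop-2-yn-1-ol
Conditions: HC≡CMgBr, THF, 0 °C; aq. NH4Cl
Reagents that add atoms: ethynylmagnesium bromide, C#C[Mg]Br
Why: Grignard addition to the aldehyde; the racemate suffices because the stereocentre is set later by the copper catalyst through an intermediate shared by both enantiomers.

Step 2
Reactants: 2 rac-1-[3,4-bis(benzyloxy)phenyl]prop-2-yn-1-ol
Product: 3 rac-1-[3,4-bis(benzyloxy)phenyl]prop-2-yn-1-yl acetate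
Conditions: Ac2O, Et3N, DMAP (cat.), CH2Cl2, 0 °C
Reagents that add atoms: acetic anhydride, CC(=O)OC(C)=O
Why: DMAP-catalysed acylation gives the propargylic ester needed as the leaving group for propargylic substitution.

Step 3
Reactants: 4 2,3-bis(benzyloxy)benzaldehyde
Product: 6 2,3-bis(benzyloxy)phenol, via aryl formate 5 (not isolated)
Conditions: mCPBA, CH2Cl2, 0 °C to rt; aq. NaHCO3 wash; then Et3N, MeOH, rt
Reagents that add atoms: mCPBA, O=C(OO)c1cccc(Cl)c1
Why: Baeyer–Villiger (Dakin-type) oxidation, in which the electron-rich aryl group migrates to give the formate, followed by mild methanolysis to the phenol.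

Step 4
Reactants: 6 2,3-bis(benzyloxy)phenol; 3 rac-1-[3,4-bis(benzyloxy)phenyl]prop-2-yn-1-yl acetate
Product: 7 1,2-bis(benzyloxy)-3-{[(1S)-1-[3,4-bis(benzyloxy)phenyl]prop-2-yn-1-yl]oxy}benzene
Conditions: Cu(MeCN)4BF4 (5 mol %), (R,R)-Ph-pybox (6 mol %), iPr2NEt, MeOH, −20 °C
Reagents that add atoms: none
Why: Copper-catalysed enantioselective propargylic etherification: the copper acetylide loses acetate to a copper allenylidene common to both enantiomers of 3, and the phenoxide attacks its γ-carbon on the face left open by the pybox ligand, which should set the (S)-centre.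

Step 5
Reactants: 7 1,2-bis(benzyloxy)-3-{[(1S)-1-[3,4-bis(benzyloxy)phenyl]prop-2-yn-1-yl]oxy}benzene
Product: 8 (2S)-7,8-bis(benzyloxy)-2-[3,4-bis(benzyloxy)phenyl]-2H-chromene
Conditions: Ph3PAuNTf2 (3 mol %), CH2Cl2, 0 °C to rt, dark
Reagents that add atoms: none
Why: Gold-catalysed 6-endo-dig intramolecular hydroarylation of an aryl propargyl ether, in which the only free ortho carbon (para to a benzyloxy group) attacks the activated terminal alkyne carbon and the stereocentre is kept because its C–O bond is not broken.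

Step 6
Reactants: 8 (2S)-7,8-bis(benzyloxy)-2-[3,4-bis(benzyloxy)phenyl]-2H-chromene
Product: 9 (2R,3S,4S)-7,8-bis(benzyloxy)-2-[3,4-bis(benzyloxy)phenyl]-3,4-dihydro-2H-chromene-3,4-diol (2,3-trans-3,4-cis)
Conditions: K2OsO2(OH)4 (2 mol %), NMO, acetone/H2O, 0 °C to rt
Reagents that add atoms: N-methylmorpholine N-oxide, C[N+]1([O-])CCOCC1; water, O
Why: Catalytic osmium syn-dihydroxylation of the flav-3-ene should take place on the face anti to the 2-aryl group, which sets C3 (S) trans to C2 and gives a stable 5-deoxy flavan-3,4-diol.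

Step 7
Reactants: 9 (2R,3S,4S)-7,8-bis(benzyloxy)-2-[3,4-bis(benzyloxy)phenyl]-3,4-dihydro-2H-chromene-3,4-diol; 10 3,5-bis(benzyloxy)phenol
Product: 11 (2R,3S,4S)-7,8-bis(benzyloxy)-2-[3,4-bis(benzyloxy)phenyl]-4-[2,4-bis(benzyloxy)-6-hydroxyphenyl]-3,4-dihydro-2H-chromen-3-ol
Conditions: 10 (4 equiv), Sc(OTf)3 (10 mol %), MeCN/CH2Cl2, −20 °C to 0 °C
Reagents that add atoms: none
Why: Friedel–Crafts arylation through the C4 benzylic cation (stabilised by O1 and the para 7-benzyloxy group), in which the phenol should attack with its less hindered carbon ortho to the free hydroxyl and on the face anti to the 3-hydroxyl to give the 3,4-trans (4α) adduct, with excess 10 suppressing a second alkylation.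

Step 8
Reactants: 11 (2R,3S,4S)-7,8-bis(benzyloxy)-2-[3,4-bis(benzyloxy)phenyl]-4-[2,4-bis(benzyloxy)-6-hydroxyphenyl]-3,4-dihydro-2H-chromen-3-ol; 3 rac-1-[3,4-bis(benzyloxy)phenyl]prop-2-yn-1-yl acetate
Product: 12 (2R,3S,4S)-7,8-bis(benzyloxy)-2-[3,4-bis(benzyloxy)phenyl]-4-[2,4-bis(benzyloxy)-6-{[(1S)-1-[3,4-bis(benzyloxy)phenyl]prop-2-yn-1-yl]oxy}phenyl]-3,4-dihydro-2H-chromen-3-ol
Conditions: Cu(MeCN)4BF4 (10 mol %), (R,R)-Ph-pybox (12 mol %), iPr2NEt, MeOH/THF, −20 °C
Reagents that add atoms: none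
Why: The same copper-catalysed enantioselective propargylic etherification as in step 4, in which the phenoxide of ring D is far more nucleophilic than the hindered secondary 3-hydroxyl and the ligand should again set the (S)-centre.

Step 9
Reactants: 12 (2R,3S,4S)-7,8-bis(benzyloxy)-2-[3,4-bis(benzyloxy)phenyl]-4-[2,4-bis(benzyloxy)-6-{[(1S)-1-[3,4-bis(benzyloxy)phenyl]prop-2-yn-1-yl]oxy}phenyl]-3,4-dihydro-2H-chromen-3-ol
Product: 13 (2R,3S,4S)-7,8-bis(benzyloxy)-2-[3,4-bis(benzyloxy)phenyl]-4-{(2S)-5,7-bis(benzyloxy)-2-[3,4-bis(benzyloxy)phenyl]-2H-chromen-8-yl}-3,4-dihydro-2H-chromen-3-ol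
Conditions: Ph3PAuNTf2 (5 mol %), CH2Cl2, 0 °C to rt, dark
Reagents that add atoms: none
Why: Cationic monovalent gold binds the terminal alkyne of 12, and carbon C4a of ring D, which is ortho to O1 and to the 5-benzyloxy group and para to the 7-benzyloxy group, attacks the terminal alkyne carbon anti to gold; rearomatisation and protodeauration of the vinyl-gold species release the 2H-chromene. The closest known reaction type is the gold- or platinum-catalysed intramolecular hydroarylation of aryl propargyl ethers to 2H-chromenes. Ring F closes in the 6-endo-dig mode; the 5-exo-dig alternative (attack on the internal carbon) would give a strained 3-methylene-dihydrobenzofuran and is not expected for terminal aryl propargyl ethers. No new stereocentre is formed, and C2 of the lower unit keeps its configuration because none of its bonds is broken; this centre later steers the hydroboration at C3. The step needs site selectivity on ring D and chemoselectivity over ionisation of the benzylic propargylic C–O bond: the first is secured by the tether, since C8 is blocked by the upper unit and C6 cannot be reached, the second by the neutral aprotic conditions, the low temperature and the very high nucleophilicity of C4a.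

Step 10
Reactants: 13 (2R,3S,4S)-7,8-bis(benzyloxy)-2-[3,4-bis(benzyloxy)phenyl]-4-{(2S)-5,7-bis(benzyloxy)-2-[3,4-bis(benzyloxy)phenyl]-2H-chromen-8-yl}-3,4-dihydro-2H-chromen-3-ol
Product: 15 octa-O-benzyl mesquitol-(4α→8)-catechin, via alkylborane 14 (not isolated)
Conditions: BH3·THF (excess), THF, 0 °C to rt; then aq. NaOH, H2O2, 0 °C
Reagents that add atoms: hydrogen peroxide, OO
Why: Hydroboration–oxidation, in which boron should add to C3 (the β-carbon of the electron-rich styrene) from the face anti to the 2-aryl group and oxidation with retention gives the 2,3-trans 3-ol (3S), the borate at the upper 3-oxygen being hydrolysed in the work-up.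

Step 11
Reactants: 15 octa-O-benzyl mesquitol-(4α→8)-catechin
Product: 16 mesquitol-(4α→8)-catechin (CNP0231186.1)
Conditions: H2 (1 atm), Pd(OH)2/C, THF/MeOH, rt
Reagents that add atoms: none
Why: Hydrogenolysis of the eight benzyl ethers, under which the flavan C2–O1 bonds and the interflavan bond of benzylated proanthocyanidins are expected to survive.

**Compound list**

1 | 3,4-bis(benzyloxy)benzaldehyde | O=Cc1ccc(OCc2ccccc2)c(OCc2ccccc2)c1 | starting material
2 | rac-1-[3,4-bis(benzyloxy)phenyl]prop-2-yn-1-ol | OC(C#C)c1ccc(OCc2ccccc2)c(OCc2ccccc2)c1 | intermediate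
3 | rac-1-[3,4-bis(benzyloxy)phenyl]prop-2-yn-1-yl acetate | CC(=O)OC(C#C)c1ccc(OCc2ccccc2)c(OCc2ccccc2)c1 | intermediate
4 | 2,3-bis(benzyloxy)benzaldehyde | O=Cc1cccc(OCc2ccccc2)c1OCc1ccccc1 | starting material
5 | 2,3-bis(benzyloxy)phenyl formate (not isolated) | O=COc1cccc(OCc2ccccc2)c1OCc1ccccc1 | intermediate
6 | 2,3-bis(benzyloxy)phenol | Oc1cccc(OCc2ccccc2)c1OCc1ccccc1 | intermediate
7 | 1,2-bis(benzyloxy)-3-{[(1S)-1-[3,4-bis(benzyloxy)phenyl]prop-2-yn-1-yl]oxy}benzene | C#C[C@H](Oc1cccc(OCc2ccccc2)c1OCc1ccccc1)c1ccc(OCc2ccccc2)c(OCc2ccccc2)c1 | intermediate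
8 | (2S)-7,8-bis(benzyloxy)-2-[3,4-bis(benzyloxy)phenyl]-2H-chromene | O(Cc5ccccc5)c1ccc([C@H]2Oc3c(ccc(OCc5ccccc5)c3OCc5ccccc5)C=C2)cc1OCc5ccccc5 | intermediate
9 | (2R,3S,4S)-7,8-bis(benzyloxy)-2-[3,4-bis(benzyloxy)phenyl]-3,4-dihydro-2H-chromene-3,4-diol | O(Cc5ccccc5)c1ccc([C@H]2Oc3c(ccc(OCc5ccccc5)c3OCc5ccccc5)[C@H](O)[C@@H]2O)cc1OCc5ccccc5 | intermediate
10 | 3,5-bis(benzyloxy)phenol | Oc1cc(OCc2ccccc2)cc(OCc2ccccc2)c1 | starting material
11 | (2R,3S,4S)-7,8-bis(benzyloxy)-2-[3,4-bis(benzyloxy)phenyl]-4-[2,4-bis(benzyloxy)-6-hydroxyphenyl]-3,4-dihydro-2H-chromen-3-ol | O(Cc5ccccc5)c1ccc([C@H]2Oc3c(ccc(OCc5ccccc5)c3OCc5ccccc5)[C@@H](c3c(OCc5ccccc5)cc(OCc5ccccc5)cc3O)[C@@H]2O)cc1OCc5ccccc5 | intermediate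
12 | (1S)-1-arylpropargyl ether of the ring D phenol of 11 (full name in step 8) | O(Cc5ccccc5)c1ccc([C@H]2Oc3c(ccc(OCc5ccccc5)c3OCc5ccccc5)[C@@H](c3c(OCc5ccccc5)cc(OCc5ccccc5)cc3O[C@H](c3ccc(OCc5ccccc5)c(OCc5ccccc5)c3)C#C)[C@@H]2O)cc1OCc5ccccc5 | intermediate
13 | (2R,3S,4S)-7,8-bis(benzyloxy)-2-[3,4-bis(benzyloxy)phenyl]-4-{(2S)-5,7-bis(benzyloxy)-2-[3,4-bis(benzyloxy)phenyl]-2H-chromen-8-yl}-3,4-dihydro-2H-chromen-3-ol | O(Cc5ccccc5)c1ccc([C@H]2Oc3c(ccc(OCc5ccccc5)c3OCc5ccccc5)[C@@H](c3c(OCc5ccccc5)cc(OCc5ccccc5)c4c3O[C@H](c3ccc(OCc5ccccc5)c(OCc5ccccc5)c3)C=C4)[C@@H]2O)cc1OCc5ccccc5 | intermediate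
14 | alkylborane from 13, drawn as the monoalkylborane: BH2 on C3 of the lower unit trans to the 2-aryl group, upper 3-oxygen as O–BH2 (not isolated) | O(Cc5ccccc5)c1ccc([C@H]2Oc3c(ccc(OCc5ccccc5)c3OCc5ccccc5)[C@@H](c3c(OCc5ccccc5)cc(OCc5ccccc5)c4c3O[C@H](c3ccc(OCc5ccccc5)c(OCc5ccccc5)c3)[C@@H](B)C4)[C@@H]2OB)cc1OCc5ccccc5 | intermediate
15 | octa-O-benzyl mesquitol-(4α→8)-catechin: (2R,3S,4S)-7,8-bis(benzyloxy)-2-[3,4-bis(benzyloxy)phenyl]-4-{(2R,3S)-5,7-bis(benzyloxy)-2-[3,4-bis(benzyloxy)phenyl]-3-hydroxy-3,4-dihydro-2H-chromen-8-yl}-3,4-dihydro-2H-chromen-3-ol | O(Cc5ccccc5)c1ccc([C@H]2Oc3c(ccc(OCc5ccccc5)c3OCc5ccccc5)[C@@H](c3c(OCc5ccccc5)cc(OCc5ccccc5)c4c3O[C@H](c3ccc(OCc5ccccc5)c(OCc5ccccc5)c3)[C@@H](O)C4)[C@@H]2O)cc1OCc5ccccc5 | intermediate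
16 | mesquitol-(4α→8)-catechin: (2R,3S,4S)-2-(3,4-dihydroxyphenyl)-4-[(2R,3S)-2-(3,4-dihydroxyphenyl)-3,5,7-trihydroxy-3,4-dihydro-2H-chromen-8-yl]-3,4-dihydro-2H-chromene-3,7,8-triol | Oc1ccc([C@H]2Oc3c(ccc(O)c3O)[C@@H](c3c(O)cc(O)c4c3O[C@H](c3ccc(O)c(O)c3)[C@@H](O)C4)[C@@H]2O)cc1O | target

**Step count**

Total: 11 steps. Longest linear sequence: 10 steps (steps 1, 2 and 4 to 11, from aldehyde 1).

**Steps most likely to fail, with fallbacks**

1. Step 8. The hindered phenoxide of 11 may attack the copper allenylidene slowly, so that uncatalysed ionisation of the electron-rich acetate (or of the product ether) takes over and the new centre forms with poor facial control. Fallback, from 3 back to 12: racemic acetate 3 is hydrolysed enantioselectively with Candida antarctica lipase B (phosphate buffer/MTBE, rt), which by the usual empirical rule for lipases should release (R)-1-[3,4-bis(benzyloxy)phenyl]prop-2-yn-1-ol F1 and leave the (S)-acetate. F1 is then joined to phenol 11 in a Mitsunobu etherification (PPh3, DIAD, toluene, 0 °C), which should give 12 with inversion; the hindered 3-hydroxyl of 11 is expected to stay untouched.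

2. Step 7. The phenol may attack the C4 cation on the face syn to the free 3-hydroxyl, since 5-deoxy flavan cations are less face-selective than their 5-oxygenated relatives. Fallback, from 9 back to 11: diol 9 is acetylated (Ac2O, pyridine, DMAP) to the 3,4-diacetate F2. Ionisation of the 4-acetate (Me3SiOTf cat., CH2Cl2, −40 °C) in the presence of 10 then passes through a cis-fused acetoxonium ion that shields the syn face, so that only the 3,4-trans 3-O-acetyl adduct F3 should form. Methanolysis (K2CO3 cat., MeOH) returns 11.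

3. Step 9. The bulky C8 substituent of ring D may hold the propargyl ether away from C4a, so that cyclisation is slow and gold-induced ionisation of the doubly activated C–O bond (loss of the side chain or epimerisation) competes. Fallback, from 10 and 3 back to 15: the ring closure is done before the two units are joined. Phenol 10 and acetate 3 give, under the conditions of step 4, the (S)-aryl propargyl ether F4. The same gold-catalysed C4–C4a closure (conditions of step 5) on this unhindered ether gives the flav-3-ene F5. Hydroboration (BH3·THF; then NaOH, H2O2) through the alkylborane F6 gives tetra-O-benzylcatechin F7. Diol 9 is then coupled with F7 (Sc(OTf)3 cat., MeCN/CH2Cl2, −20 °C), where the more nucleophilic C8 of F7 should take up the C4 cation anti to the 3-hydroxyl and give 15.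

**Further compounds**

F1 | step 8 | (R)-1-[3,4-bis(benzyloxy)phenyl]prop-2-yn-1-ol | C#C[C@@H](O)c1ccc(OCc2ccccc2)c(OCc2ccccc2)c1
F2 | step 7 | (2R,3R,4S)-7,8-bis(benzyloxy)-2-[3,4-bis(benzyloxy)phenyl]-3,4-dihydro-2H-chromene-3,4-diyl diacetate | O(Cc5ccccc5)c1ccc([C@H]2Oc3c(ccc(OCc5ccccc5)c3OCc5ccccc5)[C@H](OC(C)=O)[C@@H]2OC(C)=O)cc1OCc5ccccc5
F3 | step 7 | (2R,3S,4S)-7,8-bis(benzyloxy)-2-[3,4-bis(benzyloxy)phenyl]-4-[2,4-bis(benzyloxy)-6-hydroxyphenyl]-3,4-dihydro-2H-chromen-3-yl acetate | O(Cc5ccccc5)c1ccc([C@H]2Oc3c(ccc(OCc5ccccc5)c3OCc5ccccc5)[C@@H](c3c(OCc5ccccc5)cc(OCc5ccccc5)cc3O)[C@@H]2OC(C)=O)cc1OCc5ccccc5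
F4 | step 9 | 1,3-bis(benzyloxy)-5-{[(1S)-1-[3,4-bis(benzyloxy)phenyl]prop-2-yn-1-yl]oxy}benzene | C#C[C@H](Oc1cc(OCc2ccccc2)cc(OCc2ccccc2)c1)c1ccc(OCc2ccccc2)c(OCc2ccccc2)c1
F5 | step 9 | (2S)-5,7-bis(benzyloxy)-2-[3,4-bis(benzyloxy)phenyl]-2H-chromene | O(Cc5ccccc5)c1ccc([C@H]2Oc3cc(OCc5ccccc5)cc(OCc5ccccc5)c3C=C2)cc1OCc5ccccc5
F6 | step 9 | alkylborane from F5, BH2 on C3 trans to the 2-aryl group (not isolated) | O(Cc5ccccc5)c1ccc([C@H]2Oc3cc(OCc5ccccc5)cc(OCc5ccccc5)c3C[C@@H]2B)cc1OCc5ccccc5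
F7 | step 9 | (2R,3S)-5,7-bis(benzyloxy)-2-[3,4-bis(benzyloxy)phenyl]-3,4-dihydro-2H-chromen-3-ol (tetra-O-benzylcatechin) | O(Cc5ccccc5)c1ccc([C@H]2Oc3cc(OCc5ccccc5)cc(OCc5ccccc5)c3C[C@@H]2O)cc1OCc5ccccc5
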